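**Retrosynthetic overview**
1. Labels (seco-kaurane numbering): ring A is the cyclohexane C1–C5/C10 carrying OAc (C3), Me-18 and the lactone carbonyl C19 (C4), the C6–C7 chain (C5), Me-20 and the lactone oxygen (C10); the bicyclo[3.2.1]octanone is C8 (quaternary), C9 (C=O), C11–C14, C15, C16(=C17H2).
2. Last ring (cyclopentane C8/C14/C13/C16/C15): C8–C15 by conjugate reduction of a C7=C8 enone followed by 5-exo-tet enolate alkylation; C7=C8 by HWE of aldehyde 14 (C7) with ketophosphonate 18, whose C13 stereocentre comes from a desymmetrised cyclohexanone.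
3. Aldehyde 14 comes from tricyclic bis-lactone 11 by opening its temporary O3–C7 δ-lactone.
4. Key disconnection: the lactone O–C10 bond together with C5–C6 of 11, back to monocyclic bromoacetate 9 (photoredox radical–polar crossover); ring A itself comes from an anisic acid by asymmetric Birch reduction–methylation.
5. Enabling feature: on ring A, O3 and C6 are cis-1,3-diaxial and both anti to the C19–O–C10 bridge, so an O3–C7(=O)–C6 ester tether can deliver C6 to C5 of a C5=C10 alkene while the C4 carboxamide, 1,3 to C10, closes O–C10 from the other face. Ring order: A → δ-lactone → γ-lactone (δ-lactone then opened) → cyclopentane.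

Key step: step 6

Assumption: the sense of induction of the two chiral reagents is taken from the established models ((R)-prolinol-ether benzamide → (1S) quaternary centre; (S,S)-lithium amide → (4R)-enolate, by analogy with 4-tert-butylcyclohexanone); if either sense is the reverse, the antipodal reagent (both commercial) is used and nothing else changes.

Step 1
Reactants: 1 2-methoxy-5-methylbenzoic acid; 2 (R)-2-(methoxymethyl)pyrrolidine
Product: 4 (2-methoxy-5-methylphenyl)[(2R)-2-(methoxymethyl)pyrrolidin-1-yl]methanone, via 2-methoxy-5-methylbenzoyl chloride 3 (not isolated)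
Conditions: (COCl)2, cat. DMF, CH2Cl2, 0 °C → rt; then 2, Et3N, CH2Cl2, 0 °C
Reagents that add atoms: none
Why: Acid chloride formation followed by N-acylation should give the tertiary benzamide without touching the pyrrolidine stereocentre.

Step 2
Reactants: 4 (2-methoxy-5-methylphenyl)[(2R)-2-(methoxymethyl)pyrrolidin-1-yl]methanone
Product: 6 [(1S)-2-methoxy-1,5-dimethylcyclohexa-2,5-dien-1-yl][(2R)-2-(methoxymethyl)pyrrolidin-1-yl]methanone, via potassium amide enolate 5 (not isolated)
Conditions: K, NH3(l)/THF, t-BuOH (1 equiv), −78 °C; piperylene; then MeI, −78 °C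
Reagents that add atoms: iodomethane, CI
Why: Birch reduction–alkylation (Schultz asymmetric variant) should give the chelated potassium amide enolate 5, which is methylated at the ipso carbon on the face left open by the auxiliary, setting the quaternary centre C4 as (S).

Step 3
Reactants: 6 [(1S)-2-methoxy-1,5-dimethylcyclohexa-2,5-dien-1-yl][(2R)-2-(methoxymethyl)pyrrolidin-1-yl]methanone
Product: 7 (2S)-2-{[(2R)-2-(methoxymethyl)pyrrolidin-1-yl]carbonyl}-2,4-dimethylcyclohex-3-en-1-one
Conditions: 1 M HCl, MeOH/H2O, rt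
Reagents that add atoms: water, O
Why: Acid hydrolysis of the enol ether should unveil the C3 ketone, and the quaternary C4 prevents the C5=C10 alkene from moving into conjugation.

Step 4
Reactants: 7 (2S)-2-{[(2R)-2-(methoxymethyl)pyrrolidin-1-yl]carbonyl}-2,4-dimethylcyclohex-3-en-1-one
Product: 8 [(1S,6S)-6-hydroxy-1,3-dimethylcyclohex-2-en-1-yl][(2R)-2-(methoxymethyl)pyrrolidin-1-yl]methanone (OH trans to the carboxamide)
Conditions: Zn(BH4)2, Et2O, −30 °C
Reagents that add atoms: none
Why: Chelation-controlled hydride reduction: zinc bridging the ketone and amide carbonyls holds the amide in the carbonyl plane and Me-18 axial, so hydride should add anti to that methyl and set C3 (S) with the OH trans to C19.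

Step 5
Reactants: 8 [(1S,6S)-6-hydroxy-1,3-dimethylcyclohex-2-en-1-yl][(2R)-2-(methoxymethyl)pyrrolidin-1-yl]methanone
Product: 9 (1S,2S)-2-{[(2R)-2-(methoxymethyl)pyrrolidin-1-yl]carbonyl}-2,4-dimethylcyclohex-3-en-1-yl bromoacetate
Conditions: BrCH2COBr, pyridine, CH2Cl2, 0 °C
Reagents that add atoms: bromoacetyl bromide, O=C(Br)CBr
Why: O-Acylation of the secondary alcohol installs C6 and C7 as an ester tether on O3 with the C–Br bond as radical precursor; no stereocentre is affected.

Step 6
Reactants: 9 (1S,2S)-2-{[(2R)-2-(methoxymethyl)pyrrolidin-1-yl]carbonyl}-2,4-dimethylcyclohex-3-en-1-yl bromoacetate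
Product: 11 (1S,4S,7S,8S)-4,7-dimethyl-5,11-dioxatricyclo[5.4.0.0(4,8)]undecane-6,10-dione, via iminium lactone bromide 10 (not isolated)
Conditions: fac-Ir(ppy)3 (1 mol %), MeCN/H2O (9:1), degassed, 450 nm LEDs, 40 °C
Reagents that add atoms: water, O
Why: Photoredox radical–polar crossover: excited fac-Ir(ppy)3 reduces the C–Br bond to the electrophilic C6 radical, which adds 6-exo-trig to C5 (the less substituted carbon of C5=C10) and closes the δ-lactone; the tertiary C10 radical is oxidised by Ir(IV) to the cation, which is captured by the carbonyl oxygen of the C4 carboxamide (O–C10 bond, five-membered ring; formally 5-endo with respect to the original alkene but in fact the collapse of a 1,3-diaxial oxygen/cation pair), and water hydrolyses iminium ether 10 with C–N cleavage to the γ-lactone, releasing the auxiliary. The closest known reactions are photoredox ATRA–lactonisation (oxy-alkylation) of alkenoic acids and amides with α-bromo esters, and the halolactonisation of Birch-derived prolinol carboxamides with loss of the auxiliary. C5 is set by the tether, since C6 can only reach the alkene face that carries O3; C10 is set by C4, since the carboxamide is trans to O3 and can bridge C4/C10 only cis-1,3, so O–C10 ends anti to C6. The step needs 6-exo over 7-endo addition (ring size and polarity: electrophilic radical to the less hindered terminus, giving a tertiary radical), cyclisation before reduction (no hydrogen donor; warming populates the s-cis ester rotamer), and amide-oxygen capture before E1 loss or hydration (the amide is the best nucleophile present and is axially pre-organised).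

Step 7
Reactants: 11 (1S,4S,7S,8S)-4,7-dimethyl-5,11-dioxatricyclo[5.4.0.0(4,8)]undecane-6,10-dione
Product: 12 2-[(1S,2S,5S,8S)-2-hydroxy-1,5-dimethyl-7-oxo-6-oxabicyclo[3.2.1]octan-8-yl]-N-methoxy-N-methylacetamide
Conditions: MeNH(OMe), AlMe3, CH2Cl2, 0 °C → rt
Reagents that add atoms: N,O-dimethylhydroxylamine, CNOC
Why: Weinreb aminolysis of a lactone with the dimethylaluminium amide should open only the δ-lactone at C7 (α-CH2), because the γ-lactone carbonyl C19 is neopentyl and its opening would give only a tertiary alkoxide that recloses.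

Step 8
Reactants: 12 2-[(1S,2S,5S,8S)-2-hydroxy-1,5-dimethyl-7-oxo-6-oxabicyclo[3.2.1]octan-8-yl]-N-methoxy-N-methylacetamide
Product: 13 (1S,2S,5S,8S)-8-{2-[methoxy(methyl)amino]-2-oxoethyl}-1,5-dimethyl-7-oxo-6-oxabicyclo[3.2.1]octan-2-yl acetate
Conditions: Ac2O, Et3N, DMAP (cat.), CH2Cl2, 0 °C → rt
Reagents that add atoms: acetic anhydride, CC(=O)OC(C)=O
Why: DMAP-catalysed acetylation installs the C3 acetate of the target and, done at once, keeps the axial C3–OH from re-closing onto C7.

Step 9
Reactants: 13 (1S,2S,5S,8S)-8-{2-[methoxy(methyl)amino]-2-oxoethyl}-1,5-dimethyl-7-oxo-6-oxabicyclo[3.2.1]octan-2-yl acetate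
Product: 14 (1S,2S,5S,8S)-1,5-dimethyl-7-oxo-8-(2-oxoethyl)-6-oxabicyclo[3.2.1]octan-2-yl acetate
Conditions: Cp2Zr(H)Cl (1.5 equiv), THF, rt
Reagents that add atoms: none
Why: Schwartz-reagent reduction of the Weinreb amide stops at the aldehyde through a stable zirconated hemiaminal and should leave the acetate and the γ-lactone untouched.

Step 10
Reactants: 15 4-(prop-1-en-2-yl)cyclohexan-1-one
Product: 17 diethyl (4R)-4-(prop-1-en-2-yl)cyclohex-1-en-1-yl phosphate, via lithium enolate 16 (not isolated)
Conditions: (S,S)-bis(1-phenylethyl)amine, n-BuLi, LiCl, THF, −78 °C; then ClP(O)(OEt)2, −78 → 0 °C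
Reagents that add atoms: diethyl chlorophosphate, CCOP(=O)(Cl)OCC
Why: Enantioselective deprotonation with a chiral lithium amide (Simpkins–Koga desymmetrisation of a 4-substituted cyclohexanone) removes one of the two enantiotopic axial α-hydrogens, and O-phosphorylation fixes the C8=C9 enolate so that C13 becomes a stereocentre (R).

Step 11
Reactants: 17 diethyl (4R)-4-(prop-1-en-2-yl)cyclohex-1-en-1-yl phosphate
Product: 18 diethyl [(5R)-2-oxo-5-(prop-1-en-2-yl)cyclohexyl]phosphonate (C1 epimers)
Conditions: LDA (2.2 equiv), THF, −78 °C → rt; AcOH quench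
Reagents that add atoms: none
Why: Wiemer vinyl phosphate → β-ketophosphonate rearrangement (directed vinylic lithiation at C8, then 1,3-O→C phosphoryl shift) puts phosphorus on C8 only, so the desymmetrisation is carried over to carbon.

Step 12
Reactants: 14 (1S,2S,5S,8S)-1,5-dimethyl-7-oxo-8-(2-oxoethyl)-6-oxabicyclo[3.2.1]octan-2-yl acetate; 18 diethyl [(5R)-2-oxo-5-(prop-1-en-2-yl)cyclohexyl]phosphonate
Product: 19 (1S,2S,5S,8S)-1,5-dimethyl-7-oxo-8-{(2E)-2-[(5R)-2-oxo-5-(prop-1-en-2-yl)cyclohexylidene]ethyl}-6-oxabicyclo[3.2.1]octan-2-yl acetate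
Conditions: LiCl, i-Pr2NEt, MeCN, rt
Reagents that add atoms: none
Why: Horner–Wadsworth–Emmons olefination (Masamune–Roush conditions) should form the C7=C8 (E)-enone and join the two halves without creating a stereocentre; a minor diastereomer arising from incomplete enantiopurity of 18 should be separable here.

Step 13
Reactants: 19 (1S,2S,5S,8S)-1,5-dimethyl-7-oxo-8-{(2E)-2-[(5R)-2-oxo-5-(prop-1-en-2-yl)cyclohexylidene]ethyl}-6-oxabicyclo[3.2.1]octan-2-yl acetate
Product: 20 (1S,2S,5S,8S)-8-{(2E)-2-[(5R)-5-(3-chloroprop-1-en-2-yl)-2-oxocyclohexylidene]ethyl}-1,5-dimethyl-7-oxo-6-oxabicyclo[3.2.1]octan-2-yl acetate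
Conditions: Ca(OCl)2, CO2 (s), CH2Cl2/H2O, 0 °C
Reagents that add atoms: calcium hypochlorite, [Ca+2].[O-]Cl.[O-]Cl
Why: Ene-type allylic chlorination by HOCl should attack only the electron-rich 1,1-disubstituted alkene (the enone alkene is electron-poor) and give the 2-substituted allyl chloride; it is done this late because an allylic chloride would not survive the lithium amides of steps 10–11.

Step 14
Reactants: 20 (1S,2S,5S,8S)-8-{(2E)-2-[(5R)-5-(3-chloroprop-1-en-2-yl)-2-oxocyclohexylidene]ethyl}-1,5-dimethyl-7-oxo-6-oxabicyclo[3.2.1]octan-2-yl acetate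
Product: 22 (1S,2S,5S,8S)-1,5-dimethyl-8-{2-[(1S,5R)-6-methylidene-2-oxobicyclo[3.2.1]octan-1-yl]ethyl}-7-oxo-6-oxabicyclo[3.2.1]octan-2-yl acetate (CNP0204681.1), via lithium enolate 21 (not isolated)
Conditions: L-Selectride (1.05 equiv), THF, −78 °C; then −78 → 25 °C
Reagents that add atoms: none
Why: Tandem conjugate reduction–alkylation: hydride adds to C7 of the s-cis enone and gives specifically the C8 enolate 21, which displaces the allylic chloride (5-exo-tet) on the face of the axial C13 side chain; only the cis-bridged closure is possible, so C13 (R) dictates C8 (S).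

**Compound list**
1 | 2-methoxy-5-methylbenzoic acid | COc1ccc(C)cc1C(=O)O | starting material
2 | (R)-2-(methoxymethyl)pyrrolidine | COC[C@H]1CCCN1 | starting material
3 | 2-methoxy-5-methylbenzoyl chloride | COc1ccc(C)cc1C(Cl)=O | intermediate
4 | (2-methoxy-5-methylphenyl)[(2R)-2-(methoxymethyl)pyrrolidin-1-yl]methanone | COC[C@H]1CCCN1C(=O)c1cc(C)ccc1OC | intermediate
5 | potassium amide enolate of the 1,4-dihydrobenzamide (exocyclic C4=C19 enolate; ring C3(OMe)=C2 and C10(Me)=C5) | COC[C@H]1CCCN1C([O-])=C1C=C(C)CC=C1OC.[K+] | intermediate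
6 | [(1S)-2-methoxy-1,5-dimethylcyclohexa-2,5-dien-1-yl][(2R)-2-(methoxymethyl)pyrrolidin-1-yl]methanone | COC1=CCC(C)=C[C@]1(C)C(=O)N1CCC[C@@H]1COC | intermediate
7 | (2S)-2-{[(2R)-2-(methoxymethyl)pyrrolidin-1-yl]carbonyl}-2,4-dimethylcyclohex-3-en-1-one | O=C1CCC(C)=C[C@]1(C)C(=O)N1CCC[C@@H]1COC | intermediate
8 | [(1S,6S)-6-hydroxy-1,3-dimethylcyclohex-2-en-1-yl][(2R)-2-(methoxymethyl)pyrrolidin-1-yl]methanone (OH trans to the carboxamide) | C[C@]1(C(=O)N2CCC[C@@H]2COC)C=C(C)CC[C@@H]1O | intermediate
9 | (1S,2S)-2-{[(2R)-2-(methoxymethyl)pyrrolidin-1-yl]carbonyl}-2,4-dimethylcyclohex-3-en-1-yl bromoacetate | C[C@]1(C(=O)N2CCC[C@@H]2COC)C=C(C)CC[C@@H]1OC(=O)CBr | intermediate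
10 | iminium lactone bromide (cyclic O-alkyl iminium ether of 11 at C19 carrying the (R)-2-(methoxymethyl)pyrrolidinium unit) | O=C1C[C@H]2[C@]3(C)C(=[N+]4CCC[C@@H]4COC)O[C@@]2(C)CC[C@@H]3O1.[Br-] | intermediate
11 | (1S,4S,7S,8S)-4,7-dimethyl-5,11-dioxatricyclo[5.4.0.0(4,8)]undecane-6,10-dione (γ-lactone C19–O–C10 on one face of ring A, δ-lactone C7–O3 on the other) | O=C1C[C@H]2[C@]3(C)C(=O)O[C@@]2(C)CC[C@@H]3O1 | intermediate
12 | 2-[(1S,2S,5S,8S)-2-hydroxy-1,5-dimethyl-7-oxo-6-oxabicyclo[3.2.1]octan-8-yl]-N-methoxy-N-methylacetamide | CON(C)C(=O)C[C@H]1[C@]2(C)C(=O)O[C@@]1(C)CC[C@@H]2O | intermediate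
13 | (1S,2S,5S,8S)-8-{2-[methoxy(methyl)amino]-2-oxoethyl}-1,5-dimethyl-7-oxo-6-oxabicyclo[3.2.1]octan-2-yl acetate | CON(C)C(=O)C[C@H]1[C@]2(C)C(=O)O[C@@]1(C)CC[C@@H]2OC(C)=O | intermediate
14 | (1S,2S,5S,8S)-1,5-dimethyl-7-oxo-8-(2-oxoethyl)-6-oxabicyclo[3.2.1]octan-2-yl acetate | O=CC[C@H]1[C@]2(C)C(=O)O[C@@]1(C)CC[C@@H]2OC(C)=O | intermediate
15 | 4-(prop-1-en-2-yl)cyclohexan-1-one | CC(=C)C1CCC(=O)CC1 | starting material
16 | lithium (4R)-4-(prop-1-en-2-yl)cyclohex-1-en-1-olate | [Li+].[O-]C1=CC[C@H](C(C)=C)CC1 | intermediate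
17 | diethyl (4R)-4-(prop-1-en-2-yl)cyclohex-1-en-1-yl phosphate | CCOP(=O)(OCC)OC1=CC[C@H](C(C)=C)CC1 | intermediate
18 | diethyl [(5R)-2-oxo-5-(prop-1-en-2-yl)cyclohexyl]phosphonate (C1 epimers) | CCOP(=O)(OCC)C1C[C@H](C(C)=C)CCC1=O | intermediate
19 | (1S,2S,5S,8S)-1,5-dimethyl-7-oxo-8-{(2E)-2-[(5R)-2-oxo-5-(prop-1-en-2-yl)cyclohexylidene]ethyl}-6-oxabicyclo[3.2.1]octan-2-yl acetate | CC(=C)[C@@H]1CCC(=O)/C(=C/C[C@H]2[C@]3(C)C(=O)O[C@@]2(C)CC[C@@H]3OC(C)=O)C1 | intermediate
20 | (1S,2S,5S,8S)-8-{(2E)-2-[(5R)-5-(3-chloroprop-1-en-2-yl)-2-oxocyclohexylidene]ethyl}-1,5-dimethyl-7-oxo-6-oxabicyclo[3.2.1]octan-2-yl acetate | ClCC(=C)[C@@H]1CCC(=O)/C(=C/C[C@H]2[C@]3(C)C(=O)O[C@@]2(C)CC[C@@H]3OC(C)=O)C1 | intermediate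
21 | lithium enolate (C8=C9–OLi) formed by hydride addition to C7 of 20 | [Li+].[O-]C1=C(CC[C@H]2[C@]3(C)C(=O)O[C@@]2(C)CC[C@@H]3OC(C)=O)C[C@H](C(=C)CCl)CC1 | intermediate
22 | (1S,2S,5S,8S)-1,5-dimethyl-8-{2-[(1S,5R)-6-methylidene-2-oxobicyclo[3.2.1]octan-1-yl]ethyl}-7-oxo-6-oxabicyclo[3.2.1]octan-2-yl acetate (CNP0204681.1) | C=C1C[C@]2(CC[C@H]3[C@]4(C)C(=O)O[C@@]3(C)CC[C@@H]4OC(C)=O)C[C@H]1CCC2=O | target

**Step count**
Total steps: 14. Longest linear sequence: 12 (steps 1–9, then 12–14); the second branch (steps 10–11) joins at step 12.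

**Steps most likely to fail**

Step 6 (key step). The ester-tethered radical may be reduced before it cyclises, because only the minor s-cis ester rotamer can reach C5, and the C10 cation may lose a proton instead of being captured. The fallback uses known chemistry, sets out from 9 and returns at 11. Compound 9 is treated with N,N'-ditosylhydrazine and DBU to give the diazoacetate F1. Rh2(OAc)4 in CH2Cl2 then effects intramolecular cyclopropanation of C5=C10 from the face of the tether and gives the cyclopropane-fused δ-lactone F2. BF3·OEt2 in wet CH2Cl2 opens this acceptor cyclopropane at the tertiary carbon C10 with inversion by the amide oxygen (homo-conjugate addition) to give iminium lactone 10, which is hydrolysed to 11.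

Step 14. 1,2-Reduction of the enone, hydride displacement of the allylic chloride, or proton transfer to the enolate before ring closure may compete. The fallback sets out from 20 and returns at 22. Catalytic [(Ph3P)CuH]6 with PhMe2SiH gives the regiodefined silyl enol ether F3, which is isolated. Pd2(dba)3/dppe with Bu4N Ph3SiF2 then ionises the allylic chloride to the symmetrical 2-substituted π-allyl complex, and the fluoride-released C8 enolate closes the five-membered ring (intramolecular Tsuji–Trost allylation).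

Step 4. Hydride delivery from the wrong face is possible if zinc chelation of the ketone and amide is incomplete. The fallback sets out from 7 and returns at 9, by-passing step 5. Reduction with L-Selectride (non-chelating, attack anti to the bulky carboxamide) is used to give deliberately the C3-epimeric alcohol F4. Mitsunobu esterification of F4 with bromoacetic acid (PPh3, DIAD) inverts C3 and gives 9 directly.

Further compounds
F1 | step 6 | (1S,2S)-2-{[(2R)-2-(methoxymethyl)pyrrolidin-1-yl]carbonyl}-2,4-dimethylcyclohex-3-en-1-yl diazoacetate | C[C@]1(C(=O)N2CCC[C@@H]2COC)C=C(C)CC[C@@H]1OC(=O)C=[N+]=[N-]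
F2 | step 6 | cyclopropane-fused δ-lactone (C6 bridging C5 and C10 on the face of O3; C7(=O)–O3 lactone; C4 carboxamide retained) | O=C1[C@H]2[C@H]3[C@](C)(C(=O)N4CCC[C@@H]4COC)[C@@H](O1)CC[C@@]23C
F3 | step 14 | dimethyl(phenyl)silyl enol ether (C8=C9–OSi) of the conjugate-reduction product of 20 | ClCC(=C)[C@@H]1CCC(O[Si](C)(C)c2ccccc2)=C(CC[C@H]3[C@]4(C)C(=O)O[C@@]3(C)CC[C@@H]4OC(C)=O)C1
F4 | step 4 | [(1S,6R)-6-hydroxy-1,3-dimethylcyclohex-2-en-1-yl][(2R)-2-(methoxymethyl)pyrrolidin-1-yl]methanone (OH cis to the carboxamide) | C[C@]1(C(=O)N2CCC[C@@H]2COC)C=C(C)CC[C@H]1O
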